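**Retrosynthetic overview**

- Target 30 ⇒ dimer 22 (ring A–CH2–ring B) + ring C Mannich base 27; the last C–C bond is a C-alkylation of the only free carbon of ring B by the o-quinone methide of ring C.
- 22 ⇒ 19 by hydrogenolysis and hydrolysis: the isoxazole masks the 2-butanoyl enol of ring A, and the benzyl ester on the bridge-bearing carbon is a temporary activating group lost as CO2.
- 19 ⇒ dihydrocoumarin 15 + dimethylketene 17: ring A is closed by a ketene C-acylation/Dieckmann annulation that makes the ring C(=O)–CMe2 bond and the bond between the bridge-bearing carbon and its neighbouring C–OH carbon.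
- Enabling feature: in ring A the CMe2 carbon and the adjacent C–OH carbon are a dimethylketene unit (Me2C=C=O) lying between a nucleophilic carbon (the one that carries the CH2 bridge) and an acyl carbon (the ring C=O next to the butanoyl-bearing carbon), the alternating polarity of a cyclohexane-1,3,5-trione.
- 15 ⇒ ring B Mannich base 6 + isoxazole diester 11; benzyl ether 5 also gives ring C (bromination next to the free hydroxyl, O-methylation, Suzuki methylation). Ring order: ring B (arene) → isoxazole → temporary lactone → ring A (step 7) → ring C attached last.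

Key step: step 7

Remark: the target is achiral; the stereocentres of 14, 15, 18, 19, 20, F2 and F3 are formed as racemates and are erased before the end, so their SMILES carry no configuration. Enolised triketone rings are drawn as one tautomer. Commercial starting materials are 1, 2, 7, 8 and 16.

**Route**

Step 1
Reactants: 1 phloroglucinol (benzene-1,3,5-triol); 2 butanenitrile
Product: 4 1-(2,4,6-trihydroxyphenyl)butan-1-one, via iminium chloride 3 (not isolated)
Conditions: ZnCl2 (0.3 equiv), HCl (g), Et2O, 0 °C; then H2O, 100 °C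
Reagents that add atoms: water, O
Why: Houben–Hoesch acylation; the symmetric arene is acylated once only because the iminium salt deactivates the ring, and hydrolysis gives the ketone.

Step 2
Reactants: 4 1-(2,4,6-trihydroxyphenyl)butan-1-one
Product: 5 1-[2,4-bis(benzyloxy)-6-hydroxyphenyl]butan-1-one
Conditions: BnBr (2.1 equiv), K2CO3 (2.2 equiv), acetone, reflux
Reagents that add atoms: benzyl bromide, BrCc1ccccc1
Why: Williamson etherification; the para-hydroxyl and one of the two equivalent ortho-hydroxyls react, while the other ortho-hydroxyl stays free in its hydrogen bond to the ketone.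

Step 3
Reactants: 5 1-[2,4-bis(benzyloxy)-6-hydroxyphenyl]butan-1-one
Product: 6 1-{4,6-bis(benzyloxy)-3-[(dimethylamino)methyl]-2-hydroxyphenyl}butan-1-one
Conditions: Me2N+=CH2 I− (1.05 equiv), K2CO3 (1.5 equiv), MeCN, rt
Reagents that add atoms: N,N-dimethylmethyleneiminium iodide (Eschenmoser's salt), C=[N+](C)C.[I-]
Why: ortho-selective phenol Mannich reaction with a preformed iminium salt; the phenoxide directs the electrophile to C-3, ortho to the free hydroxyl, as in other electrophilic substitutions of 2-hydroxy-4,6-dialkoxyaryl ketones.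

Step 4
Reactants: 7 butanal oxime; 8 dibenzyl 3-oxopentanedioate
Product: 11 benzyl 5-[2-(benzyloxy)-2-oxoethyl]-3-propyl-1,2-oxazole-4-carboxylate, via hydroximoyl chloride 9 (not isolated), via nitrile oxide 10 (not isolated)
Conditions: NCS (1.05 equiv), DMF, rt; then 8, Et3N (2.2 equiv), CH2Cl2, 0 °C → rt
Reagents that add atoms: none
Why: isoxazole synthesis from a hydroximoyl chloride and a 1,3-dicarbonyl compound; the nitrile oxide carbon bonds to the central enolate carbon, loss of water aromatises the ring, and the symmetry of 8 allows only one product.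

Step 5
Reactants: 6 1-{4,6-bis(benzyloxy)-3-[(dimethylamino)methyl]-2-hydroxyphenyl}butan-1-one; 11 benzyl 5-[2-(benzyloxy)-2-oxoethyl]-3-propyl-1,2-oxazole-4-carboxylate
Product: 15 benzyl 5-[5,7-bis(benzyloxy)-8-butanoyl-2-oxo-3,4-dihydro-2H-chromen-3-yl]-3-propyl-1,2-oxazole-4-carboxylate (racemic), via ring B ammonium iodide 12 (not isolated), via ring B quinone methide 13 (not isolated), via Michael adduct 14 (not isolated)
Conditions: MeI (1.2 equiv), THF, rt, evaporate; 11 (1.3 equiv), Cs2CO3 (2 equiv), MeCN, 0 °C → rt, aq. NH4Cl work-up; then TsOH·H2O (10 mol %), toluene, 80 °C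
Reagents that add atoms: none
Why: the methiodide loses trimethylamine to an o-quinone methide, the caesium enolate of the isoxazolylacetate adds to it (Michael reaction), and acid-catalysed lactonisation of the liberated phenol onto the acetate ester gives the dihydrocoumarin with a racemic C-3.

Step 6
Reactants: 16 2-bromo-2-methylpropanoyl bromide
Product: 17 dimethylketene (2-methylprop-1-en-1-one)
Conditions: Zn dust (activated, 1.1 equiv), Et2O, N2, 0 → 35 °C, co-distilled into a −78 °C receiver, used at once
Reagents that add atoms: none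
Why: zinc-mediated 1,2-dehalogenation of an α-bromoacyl bromide, the classical laboratory preparation of dimethylketene.

Step 7
Reactants: 15 benzyl 5-[5,7-bis(benzyloxy)-8-butanoyl-2-oxo-3,4-dihydro-2H-chromen-3-yl]-3-propyl-1,2-oxazole-4-carboxylate; 17 dimethylketene
Product: 19 benzyl 7-{[4,6-bis(benzyloxy)-3-butanoyl-2-hydroxyphenyl]methyl}-5,5-dimethyl-4,6-dioxo-3-propyl-4,5,6,7-tetrahydro-1,2-benzoxazole-7-carboxylate (racemic), via spiro lactone 18 (not isolated)
Conditions: LiN(SiMe3)2 (1.05 equiv), THF, −78 °C; 17 (1.15 equiv in Et2O), −78 → −40 °C; AcOH, −78 °C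
Reagents that add atoms: none
Why: Proposed new method: the lithium enolate of lactone 15 (C-3, by far the most acidic C–H) adds through carbon to the central carbon of dimethylketene, which makes the first C–C bond and delivers, regiospecifically and with no acidic hydrogen left nearby, the α,α-dimethyl enolate that closes ring A by Dieckmann attack on the isoxazole-4-carboxylate; the expelled benzyl oxide is consumed at once by opening the aryl lactone of 18, so no free alkoxide remains for a retro-Claisen cleavage and the temporary carboxyl group ends as a benzyl ester. The closest known reactions are the Staunton–Weinreb and Hauser–Kraus annulations (a stabilised anion adds to an acceptor and the new enolate closes on a neighbouring aromatic ester) and the alkoxide-catalysed trimerisation of dimethylketene, in which an enolate is C-acylated by the ketene and the new enolate closes a 2,2-dimethylcyclohexane-1,3,5-trione by Claisen condensation. Ring A closes in the 6-(enolendo)-exo-trig mode, the isoxazole C-4/C-5 double bond holding ester and enolate cis. The one new stereocentre, the quaternary C-7 of 19, forms as a racemate and needs no control because the later decarboxylation erases it. The step needs C- and not O-acylation of the enolate and C- and not O-closure: O-acylation by a ketene gives an acyl enolate that reverts by E1cB loss of the enolate, and an enol lactone from O-closure is reopened by the alkoxide, whereas both C–C bonds persist, so the system funnels to the chelated phenoxide of 19, the most stable anion on the path.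

Step 8
Reactants: 19 benzyl 7-{[4,6-bis(benzyloxy)-3-butanoyl-2-hydroxyphenyl]methyl}-5,5-dimethyl-4,6-dioxo-3-propyl-4,5,6,7-tetrahydro-1,2-benzoxazole-7-carboxylate
Product: 21 2-(1-aminobutylidene)-6-[(3-butanoyl-2,4,6-trihydroxyphenyl)methyl]-5-hydroxy-4,4-dimethylcyclohex-5-ene-1,3-dione, via keto acid 20 (not isolated)
Conditions: H2 (1 atm), Pd/C (10 %), THF–MeOH, rt; then 40 °C
Reagents that add atoms: none
Why: catalytic hydrogenolysis cleaves both benzyl ethers, the benzyl ester and the isoxazole N–O bond, and the β-keto acid 20 with its fully substituted α-carbon loses CO2 on gentle warming, which removes the temporary carboxyl group.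

Step 9
Reactants: 21 2-(1-aminobutylidene)-6-[(3-butanoyl-2,4,6-trihydroxyphenyl)methyl]-5-hydroxy-4,4-dimethylcyclohex-5-ene-1,3-dione
Product: 22 2-butanoyl-4-[(3-butanoyl-2,4,6-trihydroxyphenyl)methyl]-3,5-dihydroxy-6,6-dimethylcyclohexa-2,4-dien-1-one
Conditions: 2 M aq. HCl, 1,4-dioxane, 70 °C
Reagents that add atoms: water, O
Why: acid hydrolysis of the primary enaminone (vinylogous amide) to the enolised 2-acyl-1,3-dione, the known last stage of the isoxazole route to β-triketones, driven by protonation of the ammonia that leaves.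

Step 10
Reactants: 5 1-[2,4-bis(benzyloxy)-6-hydroxyphenyl]butan-1-one
Product: 23 1-[4,6-bis(benzyloxy)-3-bromo-2-hydroxyphenyl]butan-1-one
Conditions: NBS (1.0 equiv), MeCN, 0 °C, dark
Reagents that add atoms: N-bromosuccinimide, O=C1CCC(=O)N1Br
Why: electrophilic aromatic bromination of an activated phenol; C-3, flanked by the hydroxyl and one benzyloxy group, is less hindered than C-5 between two benzyloxy groups and is the usual site of halogenation of 2-hydroxy-4,6-dialkoxyaryl ketones, and one equivalent of NBS in the cold avoids dibromination and α-bromination of the ketone.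

Step 11
Reactants: 23 1-[4,6-bis(benzyloxy)-3-bromo-2-hydroxyphenyl]butan-1-one
Product: 24 1-[4,6-bis(benzyloxy)-3-bromo-2-methoxyphenyl]butan-1-one
Conditions: MeI (3 equiv), K2CO3 (2 equiv), DMF, 50 °C
Reagents that add atoms: iodomethane, CI
Why: Williamson methylation of the only free hydroxyl; hindrance and chelation call for excess MeI in warm DMF, and carbonate is too weak a base to methylate the ketone α-carbon.

Step 12
Reactants: 24 1-[4,6-bis(benzyloxy)-3-bromo-2-methoxyphenyl]butan-1-one
Product: 25 1-[4,6-bis(benzyloxy)-2-methoxy-3-methylphenyl]butan-1-one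
Conditions: MeB(OH)2 (2 equiv), Pd(OAc)2 (5 mol %), SPhos (2-dicyclohexylphosphino-2',6'-dimethoxybiphenyl, 10 mol %), K3PO4 (3 equiv), toluene–H2O, 100 °C
Reagents that add atoms: methylboronic acid, CB(O)O
Why: Suzuki–Miyaura methylation; the electron-rich biaryl phosphine lets zerovalent palladium insert into the di-ortho-substituted aryl bromide, and transmetalation with the methylboronate and reductive elimination place the methyl group at the carbon fixed by the bromination, with the benzyl ethers and the ketone untouched.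

Step 13
Reactants: 25 1-[4,6-bis(benzyloxy)-2-methoxy-3-methylphenyl]butan-1-one
Product: 26 1-(4,6-dihydroxy-2-methoxy-3-methylphenyl)butan-1-one
Conditions: H2 (1 atm), Pd/C (10 %), EtOAc–MeOH, rt
Reagents that add atoms: none
Why: hydrogenolysis of the aryl benzyl ethers; the aryl methyl ether and the aryl ketone are untouched at 1 atm.

Step 14
Reactants: 26 1-(4,6-dihydroxy-2-methoxy-3-methylphenyl)butan-1-one
Product: 27 1-{3-[(dimethylamino)methyl]-2,4-dihydroxy-6-methoxy-5-methylphenyl}butan-1-one
Conditions: Me2N+=CH2 I− (1.1 equiv), CH2Cl2–MeCN, 0 °C → rt; aq. NaHCO3 work-up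
Reagents that add atoms: N,N-dimethylmethyleneiminium iodide (Eschenmoser's salt), C=[N+](C)C.[I-]
Why: Mannich reaction of an electron-rich phenol; ring C has a single unsubstituted carbon, between the two hydroxyls, so the position is fixed.

Step 15
Reactants: 27 1-{3-[(dimethylamino)methyl]-2,4-dihydroxy-6-methoxy-5-methylphenyl}butan-1-one; 22 2-butanoyl-4-[(3-butanoyl-2,4,6-trihydroxyphenyl)methyl]-3,5-dihydroxy-6,6-dimethylcyclohexa-2,4-dien-1-one
Product: 30 2-butanoyl-4-({3-butanoyl-5-[(3-butanoyl-2,6-dihydroxy-4-methoxy-5-methylphenyl)methyl]-2,4,6-trihydroxyphenyl}methyl)-3,5-dihydroxy-6,6-dimethylcyclohexa-2,4-dien-1-one, via ring C ammonium iodide 28 (not isolated), via ring C quinone methide 29 (not isolated)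
Conditions: MeI (1.1 equiv), THF, rt, evaporate; 22 (1.0 equiv), Et3N (2.5 equiv), MeCN, 0 °C → rt; then 1 M HCl
Reagents that add atoms: none
Why: N-methylation and mild base turn 27 into an o-quinone methide that is captured by the only C–H nucleophilic position of 22, the free carbon of ring B (Michael-type C-alkylation, the known way to unsymmetrical methylene-bridged acylphloroglucinols); O-alkylation is reversible and 27 has no free ring carbon, so no symmetric dimer of ring C can form.

**Compound list**

1 | phloroglucinol (benzene-1,3,5-triol) | Oc1cc(O)cc(O)c1 | starting material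
2 | butanenitrile | CCCC#N | starting material
3 | 1-(2,4,6-trihydroxyphenyl)butan-1-iminium chloride | CCCC(=[NH2+])c1c(O)cc(O)cc1O.[Cl-] | intermediate
4 | 1-(2,4,6-trihydroxyphenyl)butan-1-one | CCCC(=O)c1c(O)cc(O)cc1O | intermediate
5 | 1-[2,4-bis(benzyloxy)-6-hydroxyphenyl]butan-1-one | CCCC(=O)c1c(O)cc(OCc2ccccc2)cc1OCc1ccccc1 | intermediate
6 | 1-{4,6-bis(benzyloxy)-3-[(dimethylamino)methyl]-2-hydroxyphenyl}butan-1-one | CCCC(=O)c1c(O)c(CN(C)C)c(OCc2ccccc2)cc1OCc1ccccc1 | intermediate
7 | butanal oxime | CCCC=NO | starting material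
8 | dibenzyl 3-oxopentanedioate | O=C(CC(=O)OCc1ccccc1)CC(=O)OCc1ccccc1 | starting material
9 | N-hydroxybutanimidoyl chloride | CCCC(Cl)=NO | intermediate
10 | butanenitrile oxide | CCCC#[N+][O-] | intermediate
11 | benzyl 5-[2-(benzyloxy)-2-oxoethyl]-3-propyl-1,2-oxazole-4-carboxylate | CCCc1noc(CC(=O)OCc2ccccc2)c1C(=O)OCc1ccccc1 | intermediate
12 | 1-[4,6-bis(benzyloxy)-3-butanoyl-2-hydroxyphenyl]-N,N,N-trimethylmethanaminium iodide | CCCC(=O)c1c(O)c(C[N+](C)(C)C)c(OCc2ccccc2)cc1OCc1ccccc1.[I-] | intermediate
13 | 1-[2,4-bis(benzyloxy)-5-methylidene-6-oxocyclohexa-1,3-dien-1-yl]butan-1-one | CCCC(=O)C1=C(OCc2ccccc2)C=C(OCc2ccccc2)C(=C)C1=O | intermediate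
14 | benzyl 5-{1-(benzyloxy)-3-[4,6-bis(benzyloxy)-3-butanoyl-2-hydroxyphenyl]-1-oxopropan-2-yl}-3-propyl-1,2-oxazole-4-carboxylate (racemic) | CCCc1noc(C(Cc2c(O)c(C(=O)CCC)c(OCc3ccccc3)cc2OCc2ccccc2)C(=O)OCc2ccccc2)c1C(=O)OCc1ccccc1 | intermediate
15 | benzyl 5-[5,7-bis(benzyloxy)-8-butanoyl-2-oxo-3,4-dihydro-2H-chromen-3-yl]-3-propyl-1,2-oxazole-4-carboxylate (racemic) | CCCc1noc(C2Cc3c(OCc4ccccc4)cc(OCc4ccccc4)c(C(=O)CCC)c3OC2=O)c1C(=O)OCc1ccccc1 | intermediate
16 | 2-bromo-2-methylpropanoyl bromide | CC(C)(Br)C(=O)Br | starting material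
17 | dimethylketene (2-methylprop-1-en-1-one) | CC(C)=C=O | intermediate
18 | 5',7'-bis(benzyloxy)-8'-butanoyl-5,5-dimethyl-3-propyl-4H-spiro[1,2-benzoxazole-7,3'-chromane]-2',4,6(5H)-trione (racemic) | CCCc1noc2c1C(=O)C(C)(C)C(=O)C23Cc1c(OCc4ccccc4)cc(OCc4ccccc4)c(C(=O)CCC)c1OC3=O | intermediate
19 | benzyl 7-{[4,6-bis(benzyloxy)-3-butanoyl-2-hydroxyphenyl]methyl}-5,5-dimethyl-4,6-dioxo-3-propyl-4,5,6,7-tetrahydro-1,2-benzoxazole-7-carboxylate (racemic) | CCCc1noc2c1C(=O)C(C)(C)C(=O)C2(Cc1c(O)c(C(=O)CCC)c(OCc3ccccc3)cc1OCc1ccccc1)C(=O)OCc1ccccc1 | intermediate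
20 | 3-(1-aminobutylidene)-1-[(3-butanoyl-2,4,6-trihydroxyphenyl)methyl]-5,5-dimethyl-2,4,6-trioxocyclohexane-1-carboxylic acid (racemic) | CCCC(N)=C1C(=O)C(C)(C)C(=O)C(Cc2c(O)cc(O)c(C(=O)CCC)c2O)(C(=O)O)C1=O | intermediate
21 | 2-(1-aminobutylidene)-6-[(3-butanoyl-2,4,6-trihydroxyphenyl)methyl]-5-hydroxy-4,4-dimethylcyclohex-5-ene-1,3-dione | CCCC(N)=C1C(=O)C(Cc2c(O)cc(O)c(C(=O)CCC)c2O)=C(O)C(C)(C)C1=O | intermediate
22 | 2-butanoyl-4-[(3-butanoyl-2,4,6-trihydroxyphenyl)methyl]-3,5-dihydroxy-6,6-dimethylcyclohexa-2,4-dien-1-one | CCCC(=O)C1=C(O)C(Cc2c(O)cc(O)c(C(=O)CCC)c2O)=C(O)C(C)(C)C1=O | intermediate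
23 | 1-[4,6-bis(benzyloxy)-3-bromo-2-hydroxyphenyl]butan-1-one | CCCC(=O)c1c(O)c(Br)c(OCc2ccccc2)cc1OCc1ccccc1 | intermediate
24 | 1-[4,6-bis(benzyloxy)-3-bromo-2-methoxyphenyl]butan-1-one | CCCC(=O)c1c(OC)c(Br)c(OCc2ccccc2)cc1OCc1ccccc1 | intermediate
25 | 1-[4,6-bis(benzyloxy)-2-methoxy-3-methylphenyl]butan-1-one | CCCC(=O)c1c(OC)c(C)c(OCc2ccccc2)cc1OCc1ccccc1 | intermediate
26 | 1-(4,6-dihydroxy-2-methoxy-3-methylphenyl)butan-1-one | CCCC(=O)c1c(OC)c(C)c(O)cc1O | intermediate
27 | 1-{3-[(dimethylamino)methyl]-2,4-dihydroxy-6-methoxy-5-methylphenyl}butan-1-one | CCCC(=O)c1c(OC)c(C)c(O)c(CN(C)C)c1O | intermediate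
28 | 1-(3-butanoyl-2,6-dihydroxy-4-methoxy-5-methylphenyl)-N,N,N-trimethylmethanaminium iodide | CCCC(=O)c1c(OC)c(C)c(O)c(C[N+](C)(C)C)c1O.[I-] | intermediate
29 | 1-(2-hydroxy-6-methoxy-5-methyl-3-methylidene-4-oxocyclohexa-1,5-dien-1-yl)butan-1-one | C=C1C(=O)C(C)=C(OC)C(C(=O)CCC)=C1O | intermediate
30 | 2-butanoyl-4-({3-butanoyl-5-[(3-butanoyl-2,6-dihydroxy-4-methoxy-5-methylphenyl)methyl]-2,4,6-trihydroxyphenyl}methyl)-3,5-dihydroxy-6,6-dimethylcyclohexa-2,4-dien-1-one | CCCC(=O)C1=C(O)C(Cc2c(O)c(Cc3c(O)c(C)c(OC)c(C(=O)CCC)c3O)c(O)c(C(=O)CCC)c2O)=C(O)C(C)(C)C1=O | target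

**Step count and risks**

Total: 15 steps. Longest linear sequence: 8 steps (1 → 2 → 3 → 5 → 7 → 8 → 9 → 15); the ring C branch (1 → 2 → 10 → 11 → 12 → 13 → 14 → 15) is equally long.

Steps most likely to fail:

1. Step 7 (proposed annulation). The ketene adduct may revert or be protonated before ring closure, the ketene may be lost to oligomerisation, or the expelled benzyl oxide may cleave the new 1,3-diketone instead of the lactone. Any spiro lactone 18 left unopened would still converge on 22, since the acid of step 9 hydrolyses and decarboxylates it. Fallback with known chemistry and no annulation: set out from 4; exhaustive C-methylation with MeI and NaOMe in MeOH (the classical dearomatising gem-dimethylation of acylphloroglucinols) should give 2-butanoyl-3,5-dihydroxy-4,4-dimethylcyclohexa-2,5-dien-1-one F1 (butyrylfilicinic acid). Condensation of F1 with a second portion of 4 and aqueous formaldehyde in dilute aqueous KOH at 0 °C (classical methylene-bridge formation, symmetric by-products removed by chromatography) returns to the route at 22.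

2. Step 9. The strongly stabilised vinylogous amide may hydrolyse slowly, so that the acid and heat needed begin to break or exchange the methylene bridge or to close a xanthene by cyclodehydration. Fallback: set out from 19 and unmask while the bridge-bearing carbon is still quaternary and ring B is still benzylated. N–O cleavage with Mo(CO)6 in MeCN–H2O at 80 °C should give benzyl 3-(1-aminobutylidene)-1-{[4,6-bis(benzyloxy)-3-butanoyl-2-hydroxyphenyl]methyl}-5,5-dimethyl-2,4,6-trioxocyclohexane-1-carboxylate F2. Hydrolysis with 2 M HCl in THF at 60 °C should give benzyl 3-butanoyl-1-{[4,6-bis(benzyloxy)-3-butanoyl-2-hydroxyphenyl]methyl}-2-hydroxy-5,5-dimethyl-4,6-dioxocyclohex-2-ene-1-carboxylate F3. Hydrogenolysis (H2, Pd/C, THF–MeOH, then 40 °C) removes the three benzyl groups with loss of CO2 and returns to the route at 22.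

3. Step 15. The existing methylene bridge may exchange its units (retro-Michael cleavage and recombination) under basic conditions, or the ambident anion of 22 may be alkylated on oxygen. Fallback with the roles of the partners reversed: set out from 22 and aminomethylate its single free aromatic carbon with Eschenmoser's salt to 2-butanoyl-4-({3-butanoyl-5-[(dimethylamino)methyl]-2,4,6-trihydroxyphenyl}methyl)-3,5-dihydroxy-6,6-dimethylcyclohexa-2,4-dien-1-one F4. Heating F4 with 26 in 1,4-dioxane at 80 °C without added base (thermal loss of dimethylamine, C-alkylation of the free carbon of 26) rejoins the route at the target 30.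

**Further compounds**

F1 | step 7 | 2-butanoyl-3,5-dihydroxy-4,4-dimethylcyclohexa-2,5-dien-1-one | CCCC(=O)C1=C(O)C=C(O)C(C)(C)C1=O
F2 | step 9 | benzyl 3-(1-aminobutylidene)-1-{[4,6-bis(benzyloxy)-3-butanoyl-2-hydroxyphenyl]methyl}-5,5-dimethyl-2,4,6-trioxocyclohexane-1-carboxylate (racemic) | CCCC(N)=C1C(=O)C(C)(C)C(=O)C(Cc2c(O)c(C(=O)CCC)c(OCc3ccccc3)cc2OCc2ccccc2)(C(=O)OCc2ccccc2)C1=O
F3 | step 9 | benzyl 3-butanoyl-1-{[4,6-bis(benzyloxy)-3-butanoyl-2-hydroxyphenyl]methyl}-2-hydroxy-5,5-dimethyl-4,6-dioxocyclohex-2-ene-1-carboxylate (racemic) | CCCC(=O)C1=C(O)C(Cc2c(O)c(C(=O)CCC)c(OCc3ccccc3)cc2OCc2ccccc2)(C(=O)OCc2ccccc2)C(=O)C(C)(C)C1=O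
F4 | step 15 | 2-butanoyl-4-({3-butanoyl-5-[(dimethylamino)methyl]-2,4,6-trihydroxyphenyl}methyl)-3,5-dihydroxy-6,6-dimethylcyclohexa-2,4-dien-1-one | CCCC(=O)C1=C(O)C(Cc2c(O)c(CN(C)C)c(O)c(C(=O)CCC)c2O)=C(O)C(C)(C)C1=O
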